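The ring-A C6 side chain (an R-configured C2'' carbinol next to the C3''=C4'' methylene) is read as an E-C4''-hydroxyprenyl group whose alkene has been transposed. A titanium–tartrate epoxidation directed by the C4'' hydroxyl oxidises only the C2''=C3'' bond, sets C2''–O as R in one operation and ignores the C8 prenyl and the ring-C C2=C3 bond. Iodide formation and zinc fragmentation then move the alkene to C3''=C4''. The precursor, 6-[(E)-4-hydroxy-3-methylbut-2-enyl]-8-prenylgenistein tris-MOM ether, is built from genistein by two sigmatropic transfers from O5 (prenyl to C8, allyl to C6) and an E-selective cross-metathesis/reduction.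

Key step: step 9

Remark: C1''–C4'' number the C6 side chain outward from ring A (C1'' benzylic CH2, C2'' carbinol carbon, C3'' methyl-bearing carbon, C4'' terminal carbon); MOM = methoxymethyl.

Step 1
Reactants: 1 genistein
Product: 2 7,4'-di-O-MOM-genistein (5-OH free)
Conditions: MOMCl (2.3 equiv), K2CO3, acetone, 0 °C → rt
Reagents that add atoms: chloromethyl methyl ether, COCCl
Why: Williamson-type O-alkylation: carbonate deprotonates only the acidic, unhindered C7 and C4' phenols, whereas the C5 hydroxyl is held in a hydrogen bond to the C4 carbonyl and stays free to serve as the anchor for both later rearrangements.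

Step 2
Reactants: 2 7,4'-di-O-MOM-genistein; 3 prenyl bromide
Product: 4 5-O-prenyl-7,4'-di-O-MOM-genistein
Conditions: K2CO3, DMF, 50 °C
Reagents that add atoms: none
Why: Williamson ether synthesis: in warm DMF the remaining chelated C5 phenoxide is alkylated on oxygen by the reactive allylic bromide, giving the aryl prenyl ether needed for the sigmatropic relay.

Step 3
Reactants: 4 5-O-prenyl-7,4'-di-O-MOM-genistein
Product: 7 8-prenyl-7,4'-di-O-MOM-genistein (5-OH free), via C6 ortho-dienone 5 (not isolated), via C8 para-dienone 6 (not isolated)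
Conditions: PhNEt2, 200 °C, Ar
Reagents that add atoms: none
Why: Tandem aromatic Claisen–Cope (para-Claisen) rearrangement: a [3,3] shift from O5 places the inverted allyl unit on C6, a second [3,3] shift carries it to C8 (para to O5) with the linear prenyl connectivity restored, and enolisation gives the hydrogen-bonded phenol, which is the established thermal course for 5-O-prenyl flavonoids.

Step 4
Reactants: 7 8-prenyl-7,4'-di-O-MOM-genistein; 8 allyl bromide
Product: 9 5-O-allyl-8-prenyl-7,4'-di-O-MOM-genistein
Conditions: K2CO3, DMF, 50 °C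
Reagents that add atoms: none
Why: Williamson ether synthesis on the regenerated C5 phenol installs the allyl group that the next step will deliver to the only remaining ring-A carbon.

Step 5
Reactants: 9 5-O-allyl-8-prenyl-7,4'-di-O-MOM-genistein
Product: 11 6-allyl-8-prenyl-7,4'-di-O-MOM-genistein (5-OH free), via C6-allyl dienone 10 (not isolated)
Conditions: PhNEt2, 195 °C, Ar
Reagents that add atoms: none
Why: Aromatic Claisen rearrangement: of the two carbons ortho to O5 only C6 can rearomatise (C4a is a ring fusion) and the para carbon C8 is already substituted, so the [3,3] shift of the symmetrical allyl group followed by enolisation can only give the 6-allyl phenol.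

Step 6
Reactants: 11 6-allyl-8-prenyl-7,4'-di-O-MOM-genistein
Product: 12 6-allyl-8-prenyl-5,7,4'-tri-O-MOM-genistein
Conditions: NaH, MOMCl, DMF, 0 °C → rt
Reagents that add atoms: chloromethyl methyl ether, COCCl
Why: Williamson-type acetal formation: irreversible deprotonation with NaH breaks the C5–OH to C4=O hydrogen bond so the hindered phenoxide is capped, which removes the bidentate site that would otherwise bind titanium in the key step.

Step 7
Reactants: 12 6-allyl-8-prenyl-5,7,4'-tri-O-MOM-genistein; 13 methacrolein
Product: 14 6-[(E)-3-methyl-4-oxobut-2-enyl]-8-prenyl-5,7,4'-tri-O-MOM-genistein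
Conditions: methacrolein (10 equiv), second-generation Grubbs catalyst RuCl2(=CHPh)(H2IMes)(PCy3) (5 mol %), 1,4-benzoquinone (10 mol %), CH2Cl2, 40 °C
Reagents that add atoms: none
Why: Olefin cross-metathesis of the monosubstituted allyl alkene with methacrolein should give the trisubstituted enal with the E geometry (formyl trans to the benzylic carbon) as the thermodynamically favoured isomer, while the trisubstituted C8 prenyl alkene and the electron-poor ring-C C2=C3 bond engage the ruthenium carbene far more slowly.

Step 8
Reactants: 14 6-[(E)-3-methyl-4-oxobut-2-enyl]-8-prenyl-5,7,4'-tri-O-MOM-genistein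
Product: 15 6-[(E)-4-hydroxy-3-methylbut-2-enyl]-8-prenyl-5,7,4'-tri-O-MOM-genistein
Conditions: NaBH4, CeCl3·7H2O, MeOH/THF, −40 °C
Reagents that add atoms: none
Why: Luche reduction: cerium-activated borohydride adds 1,2 to the aldehyde much faster than to the vinylogous-ester C4 carbonyl and does not touch the alkene geometry, giving the E-allylic alcohol.

Step 9
Reactants: 15 6-[(E)-4-hydroxy-3-methylbut-2-enyl]-8-prenyl-5,7,4'-tri-O-MOM-genistein
Product: 16 6-{[(2R,3R)-3-(hydroxymethyl)-3-methyloxiran-2-yl]methyl}-8-prenyl-5,7,4'-tri-O-MOM-genistein [(2''R,3''R)-epoxy alcohol]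
Conditions: Ti(OiPr)4 (10 mol %), D-(−)-diethyl tartrate (12 mol %), t-BuOOH (2 equiv, decane), 4 Å MS, CH2Cl2, −20 °C
Reagents that add atoms: tert-butyl hydroperoxide, CC(C)(C)OO
Why: Sharpless–Katsuki asymmetric epoxidation: the C4'' alkoxide of 15 and tert-butyl peroxide replace isopropoxides on one titanium of the dimeric titanium–tartrate complex, and the η2-bound peroxide transfers its distal oxygen to the C2''=C3'' π bond inside that assembly. The closest known substrate class is the (E)-2-methyl-2-alken-1-ol, one of the fastest and most selective classes for this reaction. The oxirane is closed by a concerted, suprafacial [2+1] oxygen-atom transfer through a spiro transition state, so both C–O bonds form on one face and the E geometry is translated stereospecifically into the trans relationship of C1'' and C4''. The absolute configuration at C2'' and C3'' is reagent-controlled by the tartrate: D-(−)-diethyl tartrate should deliver oxygen to the face that gives (2''R,3''R), the mirror image of the (2S,3S) series that L-(+)-tartrate gives with E-allylic alcohols. The step needs enantioface selectivity and chemoselectivity over the C8 prenyl alkene and the ring-C C2=C3 bond; both follow because only the alkene tethered to titanium through the allylic oxygen is epoxidised, and MOM protection of all three phenols (above all the O5/C4=O chelating site) keeps the substrate from sequestering the catalyst.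

Step 10
Reactants: 16 (2''R,3''R)-epoxy alcohol
Product: 17 6-{[(2R,3S)-3-(iodomethyl)-3-methyloxiran-2-yl]methyl}-8-prenyl-5,7,4'-tri-O-MOM-genistein [(2''R,3''S)-epoxy iodide]
Conditions: I2, PPh3, imidazole, CH2Cl2, 0 °C
Reagents that add atoms: iodine, I-I
Why: Appel-type iodination: the primary C4'' alcohol is converted into an alkoxyphosphonium ion and displaced by iodide in an SN2 step under imidazole buffering, so the oxirane and both stereocentres are spatially unchanged (the C3'' descriptor changes only because iodine alters the priority order).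

Step 11
Reactants: 17 (2''R,3''S)-epoxy iodide
Product: 18 6-[(2R)-2-hydroxy-3-methylbut-3-enyl]-8-prenyl-5,7,4'-tri-O-MOM-genistein
Conditions: Zn dust, EtOH, 70 °C
Reagents that add atoms: none
Why: Zinc-mediated reductive β-elimination (Boord-type fragmentation of a 2,3-epoxy iodide): zinc inserts into the C4''–I bond and the resulting carbanionoid expels the C3''–O bond, creating the C3''=C4'' methylene and the C2'' alkoxide without ever breaking the C2''–O bond, so the R configuration is carried over.

Step 12
Reactants: 18 6-[(2R)-2-hydroxy-3-methylbut-3-enyl]-8-prenyl-5,7,4'-tri-O-MOM-genistein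
Product: 19 5,7-dihydroxy-6-[(2R)-2-hydroxy-3-methylbut-3-enyl]-3-(4-hydroxyphenyl)-8-(3-methylbut-2-enyl)chromen-4-one (CNP0105386.1)
Conditions: HCl (1.25 M in MeOH), rt
Reagents that add atoms: none
Why: Acid-catalysed acetal methanolysis (MOM cleavage) releases the three phenols as dimethoxymethane is formed, under conditions too mild to protonate the prenyl or isopropenyl alkenes or to ionise the secondary allylic carbinol, so C2'' stays R.

Compound list
1 | genistein | O=c1c(-c2ccc(O)cc2)coc2cc(O)cc(O)c12 | starting material
2 | 7,4'-di-O-MOM-genistein, 5-hydroxy-7-(methoxymethoxy)-3-[4-(methoxymethoxy)phenyl]chromen-4-one | COCOc1ccc(cc1)-c1coc2cc(OCOC)cc(O)c2c1=O | intermediate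
3 | prenyl bromide (1-bromo-3-methylbut-2-ene) | CC(C)=CCBr | starting material
4 | 5-O-prenyl-7,4'-di-O-MOM-genistein | COCOc1ccc(cc1)-c1coc2cc(OCOC)cc(OCC=C(C)C)c2c1=O | intermediate
5 | C6 ortho-dienone, 7-(methoxymethoxy)-3-[4-(methoxymethoxy)phenyl]-6-(2-methylbut-3-en-2-yl)-6H-chromene-4,5-dione (racemic, not isolated) | COCOc1ccc(cc1)C1=COC2=C(C1=O)C(=O)C(C(C)(C)C=C)C(OCOC)=C2 | intermediate
6 | C8 para-dienone, 7-(methoxymethoxy)-3-[4-(methoxymethoxy)phenyl]-8-(3-methylbut-2-enyl)-8H-chromene-4,5-dione (racemic, not isolated) | COCOc1ccc(cc1)C1=COC2=C(C1=O)C(=O)C=C(OCOC)C2CC=C(C)C | intermediate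
7 | 8-prenyl-7,4'-di-O-MOM-genistein (5-OH free) | COCOc1ccc(cc1)-c1coc2c(CC=C(C)C)c(OCOC)cc(O)c2c1=O | intermediate
8 | allyl bromide | C=CCBr | starting material
9 | 5-O-allyl-8-prenyl-7,4'-di-O-MOM-genistein | COCOc1ccc(cc1)-c1coc2c(CC=C(C)C)c(OCOC)cc(OCC=C)c2c1=O | intermediate
10 | C6-allyl dienone, 6-allyl-7-(methoxymethoxy)-3-[4-(methoxymethoxy)phenyl]-8-(3-methylbut-2-enyl)-6H-chromene-4,5-dione (racemic, not isolated) | COCOc1ccc(cc1)C1=COC2=C(C1=O)C(=O)C(CC=C)C(OCOC)=C2CC=C(C)C | intermediate
11 | 6-allyl-8-prenyl-7,4'-di-O-MOM-genistein (5-OH free) | COCOc1ccc(cc1)-c1coc2c(CC=C(C)C)c(OCOC)c(CC=C)c(O)c2c1=O | intermediate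
12 | 6-allyl-8-prenyl-5,7,4'-tri-O-MOM-genistein | COCOc1ccc(cc1)-c1coc2c(CC=C(C)C)c(OCOC)c(CC=C)c(OCOC)c2c1=O | intermediate
13 | methacrolein | CC(=C)C=O | starting material
14 | 6-[(E)-3-methyl-4-oxobut-2-enyl]-8-prenyl-5,7,4'-tri-O-MOM-genistein | O=C/C(C)=C/Cc1c(OCOC)c(CC=C(C)C)c2occ(-c3ccc(OCOC)cc3)c(=O)c2c1OCOC | intermediate
15 | 6-[(E)-4-hydroxy-3-methylbut-2-enyl]-8-prenyl-5,7,4'-tri-O-MOM-genistein | OC/C(C)=C/Cc1c(OCOC)c(CC=C(C)C)c2occ(-c3ccc(OCOC)cc3)c(=O)c2c1OCOC | intermediate
16 | (2''R,3''R)-2'',3''-epoxy-4''-hydroxy derivative of 15 | OC[C@@]1(C)O[C@@H]1Cc2c(OCOC)c(CC=C(C)C)c3occ(-c4ccc(OCOC)cc4)c(=O)c3c2OCOC | intermediate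
17 | (2''R,3''S)-2'',3''-epoxy-4''-iodo derivative | IC[C@@]1(C)O[C@@H]1Cc2c(OCOC)c(CC=C(C)C)c3occ(-c4ccc(OCOC)cc4)c(=O)c3c2OCOC | intermediate
18 | 6-[(2R)-2-hydroxy-3-methylbut-3-enyl]-8-prenyl-5,7,4'-tri-O-MOM-genistein | C=C(C)[C@H](O)Cc1c(OCOC)c(CC=C(C)C)c2occ(-c3ccc(OCOC)cc3)c(=O)c2c1OCOC | intermediate
19 | CNP0105386.1, 6-[(2R)-2-hydroxy-3-methylbut-3-enyl]-8-prenylgenistein | C=C(C)[C@H](O)Cc1c(O)c(CC=C(C)C)c2occ(-c3ccc(O)cc3)c(=O)c2c1O | target

Total step count: 12. Longest linear sequence: 12 steps (1 to 19).

Steps most likely to fail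

Step 7. Once the allyl group is used up, secondary metathesis may start to consume the C8 prenyl alkene. A ruthenium hydride may also move the allyl double bond into conjugation with ring A before coupling. The fallback runs the metathesis while no prenyl group is present and brings the C8 prenyl in last by cross-coupling; this detour also bypasses the Claisen–Cope step. It sets out from 2. O-Allylation (allyl bromide, K2CO3, DMF) should give 5-O-allyl-7,4'-di-O-MOM-genistein F1. Aromatic Claisen rearrangement (PhNEt2, 195 °C) should move the allyl group to C6, where the ortho-dienone enolises before any second shift, giving 6-allyl-7,4'-di-O-MOM-genistein F2. NaH/MOMCl should give 6-allyl-5,7,4'-tri-O-MOM-genistein F3. Cross-metathesis with methacrolein under the conditions of step 7 should give the prenyl-free (E)-enal F4. N-Iodosuccinimide in DMF should iodinate C8, the only unsubstituted carbon of ring A, giving the 8-iodo (E)-enal F5; the enal alkene is deactivated towards iodonium. Luche reduction should give the 8-iodo (E)-allylic alcohol F6. Stille coupling with tributyl(3-methylbut-2-enyl)stannane (Pd(PPh3)4, DMF, 90 °C) should attach the linear prenyl group and return to the route at 15.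

Step 9. Titanium may bind to the chromone carbonyl and the acetal oxygens, slowing turnover so that an unselective background oxidation lowers the enantiomeric purity. The new oxirane may also be opened under Lewis acid by a neighbouring C5 or C7 acetal oxygen. The fallback is metal-free and sets out from enal 14. Amine-salt (iminium) catalysed epoxidation with aqueous H2O2 is a known method for α-branched enals. The catalyst would be 9-amino-9-deoxy-epi-quinine, or its quinidine-derived pseudoenantiomer, as the salt with 3,3'-bis(2,4,6-triisopropylphenyl)-1,1'-binaphthyl-2,2'-diyl hydrogen phosphate; the antipode that gives 2''R would be chosen by correlation. This should give the (2''R,3''S)-epoxy aldehyde F7. NaBH4 in MeOH at −40 °C should then reduce the aldehyde and return to the route at 16.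

Step 12. A freed ortho phenol may cyclise under acid onto the prenyl or isopropenyl alkene, or the allylic carbinol may ionise, before the third and most hindered acetal is cleaved. The fallback avoids Brønsted acid and sets out from 18. TMSOTf with 2,2'-bipyridyl in CH2Cl2/MeCN at 0 °C should exchange the three aryl MOM ethers for trimethylsilyl ethers and silylate the carbinol, giving the tetrakis(trimethylsilyl) ether F8. Water followed by dilute aqueous citric acid in THF at room temperature should hydrolyse all four silyl ethers and return to the route at 19.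

Further compounds
F1 | step 7 | 5-O-allyl-7,4'-di-O-MOM-genistein | COCOc1ccc(cc1)-c1coc2cc(OCOC)cc(OCC=C)c2c1=O
F2 | step 7 | 6-allyl-7,4'-di-O-MOM-genistein (5-OH free) | COCOc1ccc(cc1)-c1coc2cc(OCOC)c(CC=C)c(O)c2c1=O
F3 | step 7 | 6-allyl-5,7,4'-tri-O-MOM-genistein | COCOc1ccc(cc1)-c1coc2cc(OCOC)c(CC=C)c(OCOC)c2c1=O
F4 | step 7 | 6-[(E)-3-methyl-4-oxobut-2-enyl]-5,7,4'-tri-O-MOM-genistein | O=C/C(C)=C/Cc1c(OCOC)cc2occ(-c3ccc(OCOC)cc3)c(=O)c2c1OCOC
F5 | step 7 | 8-iodo-6-[(E)-3-methyl-4-oxobut-2-enyl]-5,7,4'-tri-O-MOM-genistein | O=C/C(C)=C/Cc1c(OCOC)c(I)c2occ(-c3ccc(OCOC)cc3)c(=O)c2c1OCOC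
F6 | step 7 | 8-iodo-6-[(E)-4-hydroxy-3-methylbut-2-enyl]-5,7,4'-tri-O-MOM-genistein | OC/C(C)=C/Cc1c(OCOC)c(I)c2occ(-c3ccc(OCOC)cc3)c(=O)c2c1OCOC
F7 | step 9 | (2''R,3''S)-2'',3''-epoxy-4''-oxo derivative (epoxy aldehyde) | O=C[C@@]1(C)O[C@@H]1Cc2c(OCOC)c(CC=C(C)C)c3occ(-c4ccc(OCOC)cc4)c(=O)c3c2OCOC
F8 | step 12 | 5,7,4',2''-tetrakis-O-(trimethylsilyl) derivative of 19 | C=C(C)[C@H](O[Si](C)(C)C)Cc1c(O[Si](C)(C)C)c(CC=C(C)C)c2occ(-c3ccc(O[Si](C)(C)C)cc3)c(=O)c2c1O[Si](C)(C)C
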